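# Proposed synthesis of [(2R,3S,4S)-2-(4-hydroxy-3-methoxyphenyl)-4-(4-hydroxy-3-methoxybenzyl)oxolan-3-yl]methyl (2R)-2-methylbutanoate (21)

## The problem

Compound 21 is an oxolane (O1, C2 to C5) with a 4-hydroxy-3-methoxyphenyl group on C2, an acyloxymethyl arm on C3 and a 4-hydroxy-3-methoxybenzyl group on C4. The C2 and C3 substituents are trans, the C3 and C4 substituents are cis, and the ring is (2R,3S,4S). The ester is that of (R)-2-methylbutanoic acid; its remote stereocentre cannot be controlled from the ring and has to be bought.

C3 and C4 must be set absolutely. C2 is a benzylic ether carbon para to an oxygen, so it ionises readily. It can therefore be formed last and directed by C3, the 2,3-trans isomer being both the less hindered and the more stable one.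

The two primary oxygens, O1 on C5 and the oxygen of the C3 arm, begin at the same oxidation level and must be told apart: one closes the ring, the other carries the ester.

The phenols need protection through the organometallic step. The ester tolerates neither hydride nor strong base, and its α-centre can epimerise if the acid is over-activated. The C2–O1 bond is open to acid (re-ionisation, Friedel–Crafts capture by the second arene) and, more slowly, to hydrogenolysis.

The enabling feature is that the chain made of the arm CH2O carbon, C3, C4 and C5 is a latent butyrolactone. With C5 as the carbonyl carbon and the arm carbon as the γ-carbon, the C2 carbon becomes a β-substituent and the arylmethyl group an α-substituent. The cis relation on the oxolane then becomes a trans relation on the lactone. A trans-α,β-disubstituted lactone is what conjugate addition followed by enolate alkylation delivers, and a removable group on the γ-carbon can make both additions face-selective.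

## Retrosynthesis

**21 to 18 and 19.** The last bonds formed are the two phenolic O–H bonds and the ester C–O bond. Removing the benzyl groups in thought gives dibenzyl ether 20, and cutting its acyl–oxygen bond gives alcohol 18 and acid 19. The ester is introduced late because hydride and fluoride steps precede it. Carrying free phenols instead would force a chemoselective acylation. Alcohol 18 has a single hydroxyl, so no selectivity is asked; the forward steps must keep the α-centre of 19 intact and cleave aryl benzyl ethers without opening the benzylic ring bond.

**18 to 16 and 15.** The hydroxymethyl group on C3 of 18 is read as the stump of a 1,2-diol. Adding one carbon gives diol 16 and its silyl ether 15. This step backwards in simplicity allows the arm carbon to be a stereocentre, and so a controller, earlier in the route. The carbon is removed only after the ring is closed and the sulfur is gone, so periodate meets neither a dithiane nor a second free hydroxymethyl group. The forward reaction must reduce the α-branched β-alkoxy aldehyde 17 before it can epimerise.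

**15 to 14 and 13.** The ring is opened at O1–C2. The neighbouring cut, C5–O1, would need a configurationally defined benzylic alkoxide displacing a primary leaving group, and nothing controls the ketone reduction that would set that carbinol. Cutting at the benzylic carbon lets a cation erase the carbinol configuration and lets C3 decide. Triol 14 arises from keto lactone 13 in one hydride reduction, which also converts the lactone carbonyl into C5 with its hydroxyl. Keto lactone 13 has one stereocentre fewer than 15. The closure needs an acid mild enough to spare the silyl ether, because a free terminal hydroxyl could close a different five-membered ring; the secondary hydroxyl can only reach a four-membered one.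

**13 to 12.** The aryl ketone of 13 is the hydrolysis product of dithiane 12, so C2 is carried as a masked acyl anion. Unmasking at the lactone stage, before any hydroxyl is free, prevents internal trapping of the thionium ion and keeps sulfur away from every later oxidant.

**12 to 4, 7 and 9.** Two bonds are cut: the bond from the dithiane carbon to the lactone β-carbon (C2–C3 of the target) and the bond from the lactone α-carbon to the benzylic CH2 (C4–CH2 of the target). The polarity is natural: the β-carbon of butenolide 4 is electrophilic, the α-carbon of the derived enolate is nucleophilic, and lithiated dithiane 7 supplies the acyl anion. Cutting the central C3–C4 bond would require a cross-coupling of two different enolates, and cutting the aryl–carbon bonds would leave the stereotriad to be built without the arenes. The three fragments are of similar size and the only stereocentre left is the bought one in 4. The forward reaction must add 1,4 and anti to the silyloxymethyl group, and then alkylate trans with bromide 9.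

**4 to 3 and 1; 7 to 5 and 6; 9 to 8.** Butenolide 4 is the silyl ether of 3, the Baeyer–Villiger product of cellulose-derived levoglucosenone 1. Alcohol 3 can also be purchased, which would shorten the route by one step. C1 of 1 becomes the (S)-configured C5 of 4, and tracing the anti addition and trans alkylation through to the oxolane gives (3S,4S), the series required. A tert-butyldiphenylsilyl ether is preferred to the other common bulky choice, a trityl ether, because it survives the acid used for ring closure. Dithiane 7 comes from O-benzylvanillin 5 and propane-1,3-dithiol 6. Bromide 9 comes from benzylic alcohol 8.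

## Roads not taken

**Alternative 1:** The oxolane is cut at C2–C3 and C4–C5. C2, O1 and C5 come from a three-atom carbonyl ylide, and C3 and C4 from the double bond of the menthyloxybutenolide A1. In the forward direction fluoride releases the aryl carbonyl ylide A3 from the α-chlorobenzyl silylmethyl ether A2. Its (3+2) cycloaddition to A1, anti to the menthyloxy group, gives the cis-fused bicyclic lactone A4.

- Merits: the ring, two C–C bonds and the cis C3/C4 relation arise in one step. C2 arrives at the ether oxidation level, so no dithiane, mercury salt or reduction–closure sequence is needed. The auxiliary is cheap.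
- Weak points: nothing in A1 or A3 fixes which ylide terminus bonds to the α-carbon, or the endo/exo approach that sets C2. In A4 the C4 arm is an acetal carbon that must still become an arylmethyl group. That requires opening the lactone acetal, adding an aryl-metal reagent and reductively removing a benzylic hydroxyl, in a molecule whose C2–O1 bond is itself benzylic.
- Comparison: this road reaches the ring faster and avoids sulfur and mercury, which is a real advantage. The chosen plan sets against it that both regiochemical questions are settled by polarity, that each aryl ring arrives with its one-carbon link in place, and that no benzylic deoxygenation is needed beside the ring.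

**Alternative 2:** The two exocyclic bonds C3–CH2O and C4–CH2Ar are cut and traced to the two carbons of dichloroketene A6. The ring is preformed as the 2-aryl-2,5-dihydrofuran A5, made by an enantioselective Heck arylation with Pd(OAc)2 and a chiral phosphine. In the key step A6, generated in situ by zinc-mediated dehalogenation, adds suprafacially to the C3=C4 bond of A5 on the face away from the aryl group to give the cis-fused dichlorocyclobutanone A7.

- Merits: the absolute configuration comes from a catalyst, so no chiral-pool carbon has to be excised. C2 is set first and directs the rest. The cis relation of the two arms follows from the ring fusion.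
- Weak points: the alkene of A5 is almost unpolarised, so the orientation of the ketene (carbonyl carbon on C3) is not secured. The Heck step can give double-bond isomers and must work with an electron-rich aryl partner. A7 must then be cleaved between the carbonyl and dichloromethylene carbons, after which the second aryl ring still has to be attached to the C4 arm and the new benzylic position reduced, again next to the benzylic ring ether.
- Comparison: in the source of chirality this road is better. The chosen plan sets against it substrate-controlled selectivity at every stage and an arylmethyl group that is introduced intact.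

**Alternative 3:** Only O1–C2 is cut. The twofold-symmetric diol A8 is acylated once with acid 19; either hydroxyl gives the same monoester A9. The primary alkoxy radical of A9, generated through a hypoiodite with PhI(OAc)2 and I2, abstracts the benzylic hydrogen five atoms away through a six-membered transition state. Oxidation of the benzylic radical and capture by the same oxygen gives A10, which is identical with 20.

- Merits: this is the shortest road by a wide margin. The symmetry removes the problem of telling the two hydroxymethyl groups apart. The 1,5-geometry selects the correct benzylic CH2, since the other is only four atoms away. There is no sulfur, no mercury and no excised carbon.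
- Weak points: the oxidant system can iodinate or oxidise the electron-rich alkoxyarenes. A primary alkoxy radical can fragment with loss of formaldehyde. The new C2–H bond of A10 is more easily abstracted than the C–H bond being functionalised. The configuration at C2 rests on an uncontrolled cation capture.
- Comparison: in step count and atom economy this road is clearly better, and if the etherification ran cleanly it would be the route of choice. The chosen plan sets against it that the oxidation level of C2 is carried in from the start as a dithiane. It never has to be created by C–H oxidation on an electron-rich substrate, and every step is a known transformation of its substrate class. The price is roughly twice the number of steps.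

Key step: step 5

## Route

Assumption: compounds 1, 5, 6, 8 and 19 are taken as commercial, 19 as the pure (R)-enantiomer; oxolane atoms are numbered O1, C2 (aryl), C3 (acyloxymethyl), C4 (arylmethyl), C5.

Step 1
Reactants: 1 levoglucosenone
Product: 3 (S)-5-(hydroxymethyl)furan-2(5H)-one, via formate ester 2 (not isolated)
Conditions: 30% aq H2O2, H2O, 0 to 50 °C; then Amberlyst 15 (H+ form), 45 °C
Reagents that add atoms: none
Why: Baeyer–Villiger oxidation of the bicyclic enone: the acetal carbon migrates in preference to the vinylic carbon, the acyl orthoformate collapses to butenolide formate 2, and acid hydrolysis removes the formyl group. The stereocentre is not involved, so the (S)-configuration of 3 comes directly from C1 of 1; the inserted oxygen leaves with the formyl carbon, so no peroxide atom remains in 3.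

Step 2
Reactants: 3 (S)-5-(hydroxymethyl)furan-2(5H)-one
Product: 4 (S)-5-[(tert-butyldiphenylsilyloxy)methyl]furan-2(5H)-one
Conditions: TBDPSCl, imidazole, DMF, 0 °C to rt
Reagents that add atoms: tert-butyl(chloro)diphenylsilane, CC(C)(C)[Si](Cl)(c1ccccc1)c1ccccc1
Why: Silylation of a primary alcohol with a silyl chloride and imidazole; the weakly basic medium does not deprotonate the γ-position, so the stereocentre is retained. The bulky silyl group shields one face of the butenolide and later survives the acid of step 8.

Step 3
Reactants: 5 4-benzyloxy-3-methoxybenzaldehyde (O-benzylvanillin), 6 propane-1,3-dithiol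
Product: 7 2-(4-benzyloxy-3-methoxyphenyl)-1,3-dithiane
Conditions: BF3·OEt2 (cat.), CH2Cl2, 0 °C to rt
Reagents that add atoms: none
Why: Lewis-acid-catalysed dithioacetalisation of an aromatic aldehyde; the benzyl and methyl ethers are inert under these conditions, and the product has the acidic C2–H needed for umpolung.

Step 4
Reactants: 8 4-benzyloxy-3-methoxybenzyl alcohol
Product: 9 4-benzyloxy-3-methoxybenzyl bromide
Conditions: PBr3, Et2O, 0 °C
Reagents that add atoms: phosphorus tribromide, BrP(Br)Br
Why: Conversion of an electron-rich benzylic alcohol into its bromide through the alkyl phosphite (SN2 by bromide); the bromide is used without chromatography because it ionises easily.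

Step 5
Reactants: 7 2-(4-benzyloxy-3-methoxyphenyl)-1,3-dithiane, 4 (S)-5-[(tert-butyldiphenylsilyloxy)methyl]furan-2(5H)-one, 9 4-benzyloxy-3-methoxybenzyl bromide
Product: 12 (3S,4S,5S)-3-(4-benzyloxy-3-methoxybenzyl)-4-[2-(4-benzyloxy-3-methoxyphenyl)-1,3-dithian-2-yl]-5-[(tert-butyldiphenylsilyloxy)methyl]oxolan-2-one, via lithiated dithiane 10 (not isolated), via lithium lactone enolate 11 (not isolated)
Conditions: 7, n-BuLi, THF, −78 °C; then 4, −78 °C; then 9, DMPU, −78 to −20 °C
Reagents that add atoms: none
Why: n-BuLi deprotonates 7 at the dithiane carbon to give the sulfur- and aryl-stabilised carbanion 10, which adds in a Michael sense to C4 of butenolide 4; the lithium enolate 11 so formed is C-alkylated by benzylic bromide 9 in an SN2 step, so the future C2–C3 and C4–CH2 bonds of the target form in one flask. The closest known reaction type is the tandem conjugate addition–enolate alkylation of 2-aryl-2-lithio-1,3-dithianes with furan-2(5H)-ones, including members that carry a protected hydroxymethyl group on C5, which is the standard entry to trans-dibenzylbutyrolactone lignans. No ring is closed. The β-stereocentre (lactone C4, later C3 of the oxolane) is controlled by the C5 silyloxymethyl group: the nucleophile approaches the flat butenolide on the face opposite to it. The α-stereocentre (lactone C3, later C4 of the oxolane) is controlled by the new quaternary dithianyl group, which blocks one face of the enolate so that the electrophile enters trans. The step needs 1,4- rather than 1,2-addition, which the soft, hindered, delocalised aryl dithiane anion in THF at −78 °C secures. It also needs C-alkylation at a useful rate, secured by the reactive benzylic bromide and DMPU, and no γ-deprotonation of 4, disfavoured because the anion is a poor kinetic base at low temperature. The trans,trans lactone is also the most stable diastereomer, so neither new centre is at risk during work-up.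

Step 6
Reactants: 12 (3S,4S,5S)-3-(4-benzyloxy-3-methoxybenzyl)-4-[2-(4-benzyloxy-3-methoxyphenyl)-1,3-dithian-2-yl]-5-[(tert-butyldiphenylsilyloxy)methyl]oxolan-2-one
Product: 13 (3S,4S,5S)-3-(4-benzyloxy-3-methoxybenzyl)-4-(4-benzyloxy-3-methoxybenzoyl)-5-[(tert-butyldiphenylsilyloxy)methyl]oxolan-2-one
Conditions: Hg(ClO4)2·3H2O, CaCO3, THF/H2O, 0 °C
Reagents that add atoms: water, O
Why: Thiophilic hydrolysis of a dithioacetal: divalent mercury binds sulfur, water adds to the thionium ion and the aryl ketone is released, while CaCO3 takes up the acid so that the silyl ether and the β-acyloxy ketone are not disturbed. The α-hydrogen of the new ketone sits on a centre that already has the more stable trans,trans arrangement.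

Step 7
Reactants: 13 (3S,4S,5S)-3-(4-benzyloxy-3-methoxybenzyl)-4-(4-benzyloxy-3-methoxybenzoyl)-5-[(tert-butyldiphenylsilyloxy)methyl]oxolan-2-one
Product: 14 (2S,3R,4S)-2-(4-benzyloxy-3-methoxybenzyl)-3-[(4-benzyloxy-3-methoxyphenyl)(hydroxy)methyl]-5-(tert-butyldiphenylsilyloxy)pentane-1,4-diol (both epimers at the benzylic carbinol)
Conditions: LiAlH4, THF, 0 °C
Reagents that add atoms: none
Why: Hydride reduction of the lactone to the 1,4-diol and of the ketone to the benzylic alcohol; the carbinol centre forms unselectively, which does not matter because it is ionised in step 8. Benzyl and silyl ethers are inert to LiAlH4 at this temperature.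

Step 8
Reactants: 14 (2S,3R,4S)-2-(4-benzyloxy-3-methoxybenzyl)-3-[(4-benzyloxy-3-methoxyphenyl)(hydroxy)methyl]-5-(tert-butyldiphenylsilyloxy)pentane-1,4-diol
Product: 15 (1S)-1-[(2R,3S,4S)-4-(4-benzyloxy-3-methoxybenzyl)-2-(4-benzyloxy-3-methoxyphenyl)oxolan-3-yl]-2-(tert-butyldiphenylsilyloxy)ethan-1-ol
Conditions: CSA (cat.), CH2Cl2, 0 °C
Reagents that add atoms: none
Why: Acid-catalysed SN1 cycloetherification: the 4-alkoxybenzylic alcohol ionises under mild acid and the cation is captured by the C5 hydroxyl to close the five-membered ring; the secondary hydroxyl could only form an oxetane and the silylated oxygen is not nucleophilic. The new C2 centre is set by C3: the aryl group goes trans to the C3 side chain (and so trans to the C4 group as well), the less hindered approach and the more stable isomer, to which any cis product should equilibrate since ionisation is reversible. A weak acid and low temperature keep Friedel–Crafts capture by the other arene in check.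

Step 9
Reactants: 15 (1S)-1-[(2R,3S,4S)-4-(4-benzyloxy-3-methoxybenzyl)-2-(4-benzyloxy-3-methoxyphenyl)oxolan-3-yl]-2-(tert-butyldiphenylsilyloxy)ethan-1-ol
Product: 16 (1S)-1-[(2R,3S,4S)-4-(4-benzyloxy-3-methoxybenzyl)-2-(4-benzyloxy-3-methoxyphenyl)oxolan-3-yl]ethane-1,2-diol
Conditions: Bu4NF, THF, 0 °C to rt
Reagents that add atoms: none
Why: Fluoride-mediated cleavage of the silyl ether, driven by Si–F bond formation; nothing else in 15 reacts with fluoride.

Step 10
Reactants: 16 (1S)-1-[(2R,3S,4S)-4-(4-benzyloxy-3-methoxybenzyl)-2-(4-benzyloxy-3-methoxyphenyl)oxolan-3-yl]ethane-1,2-diol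
Product: 18 [(2R,3S,4S)-4-(4-benzyloxy-3-methoxybenzyl)-2-(4-benzyloxy-3-methoxyphenyl)oxolan-3-yl]methanol, via oxolane carbaldehyde 17 (not isolated)
Conditions: NaIO4, THF/H2O, 0 °C; extractive work-up; then NaBH4, MeOH, 0 °C
Reagents that add atoms: none
Why: Periodate glycol cleavage through the cyclic periodate ester removes the carbon that carried the controlling stereocentre, and the α-branched aldehyde 17 is reduced at once by NaBH4, before it can epimerise at C3 or lose the ring oxygen by β-elimination. No sulfur is present at this stage, so periodate has no competing substrate.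

Step 11
Reactants: 18 [(2R,3S,4S)-4-(4-benzyloxy-3-methoxybenzyl)-2-(4-benzyloxy-3-methoxyphenyl)oxolan-3-yl]methanol, 19 (R)-2-methylbutanoic acid
Product: 20 [(2R,3S,4S)-4-(4-benzyloxy-3-methoxybenzyl)-2-(4-benzyloxy-3-methoxyphenyl)oxolan-3-yl]methyl (2R)-2-methylbutanoate
Conditions: DCC, DMAP (cat.), CH2Cl2, 0 °C to rt
Reagents that add atoms: none
Why: Steglich esterification of the only free hydroxyl; a catalytic amount of DMAP at 0 °C keeps the acylpyridinium short-lived, so the α-stereocentre of 19 should be carried over unchanged.

Step 12
Reactants: 20 [(2R,3S,4S)-4-(4-benzyloxy-3-methoxybenzyl)-2-(4-benzyloxy-3-methoxyphenyl)oxolan-3-yl]methyl (2R)-2-methylbutanoate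
Product: 21 [(2R,3S,4S)-2-(4-hydroxy-3-methoxyphenyl)-4-(4-hydroxy-3-methoxybenzyl)oxolan-3-yl]methyl (2R)-2-methylbutanoate
Conditions: H2 (1 atm), 10% Pd/C, EtOAc, rt
Reagents that add atoms: none
Why: Hydrogenolysis of the two aryl benzyl ethers; these cleave much faster than the benzylic C2–O1 bond of the ring, so in a neutral aprotic solvent at 1 atm, with the reaction stopped when 20 is consumed, the oxolane and the ester should remain intact.

## Compound list

1 | levoglucosenone, (1S,5R)-6,8-dioxabicyclo[3.2.1]oct-2-en-4-one | O=C1C=C[C@H]2CO[C@@H]1O2 | starting material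
2 | [(2S)-5-oxo-2,5-dihydrofuran-2-yl]methyl formate | O=C1C=C[C@@H](COC=O)O1 | intermediate
3 | (S)-5-(hydroxymethyl)furan-2(5H)-one | O=C1C=C[C@@H](CO)O1 | intermediate
4 | (S)-5-[(tert-butyldiphenylsilyloxy)methyl]furan-2(5H)-one | O=C1C=C[C@@H](CO[Si](c2ccccc2)(c2ccccc2)C(C)(C)C)O1 | intermediate
5 | 4-benzyloxy-3-methoxybenzaldehyde (O-benzylvanillin) | COc1cc(C=O)ccc1OCc1ccccc1 | starting material
6 | propane-1,3-dithiol | SCCCS | starting material
7 | 2-(4-benzyloxy-3-methoxyphenyl)-1,3-dithiane | COc1cc(C2SCCCS2)ccc1OCc1ccccc1 | intermediate
8 | 4-benzyloxy-3-methoxybenzyl alcohol | COc1cc(CO)ccc1OCc1ccccc1 | starting material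
9 | 4-benzyloxy-3-methoxybenzyl bromide | COc1cc(CBr)ccc1OCc1ccccc1 | intermediate
10 | 2-lithio-2-(4-benzyloxy-3-methoxyphenyl)-1,3-dithiane | COc1cc(C2([Li])SCCCS2)ccc1OCc1ccccc1 | intermediate
11 | lithium enolate of (4S,5S)-4-[2-(4-benzyloxy-3-methoxyphenyl)-1,3-dithian-2-yl]-5-[(tert-butyldiphenylsilyloxy)methyl]oxolan-2-one | [Li]OC1=C[C@H](C2(c3ccc(OCc4ccccc4)c(OC)c3)SCCCS2)[C@@H](CO[Si](c2ccccc2)(c2ccccc2)C(C)(C)C)O1 | intermediate
12 | (3S,4S,5S)-3-(4-benzyloxy-3-methoxybenzyl)-4-[2-(4-benzyloxy-3-methoxyphenyl)-1,3-dithian-2-yl]-5-[(tert-butyldiphenylsilyloxy)methyl]oxolan-2-one (all substituents trans) | O=C1[C@@H](Cc2ccc(OCc3ccccc3)c(OC)c2)[C@H](C2(c3ccc(OCc4ccccc4)c(OC)c3)SCCCS2)[C@@H](CO[Si](c2ccccc2)(c2ccccc2)C(C)(C)C)O1 | intermediate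
13 | (3S,4S,5S)-3-(4-benzyloxy-3-methoxybenzyl)-4-(4-benzyloxy-3-methoxybenzoyl)-5-[(tert-butyldiphenylsilyloxy)methyl]oxolan-2-one | O=C1[C@@H](Cc2ccc(OCc3ccccc3)c(OC)c2)[C@H](C(=O)c2ccc(OCc3ccccc3)c(OC)c2)[C@@H](CO[Si](c2ccccc2)(c2ccccc2)C(C)(C)C)O1 | intermediate
14 | (2S,3R,4S)-2-(4-benzyloxy-3-methoxybenzyl)-3-[(4-benzyloxy-3-methoxyphenyl)(hydroxy)methyl]-5-(tert-butyldiphenylsilyloxy)pentane-1,4-diol, both epimers at the benzylic carbinol | OC[C@@H](Cc1ccc(OCc2ccccc2)c(OC)c1)[C@H](C(O)c1ccc(OCc2ccccc2)c(OC)c1)[C@H](O)CO[Si](c1ccccc1)(c1ccccc1)C(C)(C)C | intermediate
15 | (1S)-1-[(2R,3S,4S)-4-(4-benzyloxy-3-methoxybenzyl)-2-(4-benzyloxy-3-methoxyphenyl)oxolan-3-yl]-2-(tert-butyldiphenylsilyloxy)ethan-1-ol | CC(C)(C)[Si](c1ccccc1)(c1ccccc1)OC[C@@H](O)[C@@H]1[C@H](Cc2ccc(OCc3ccccc3)c(OC)c2)CO[C@H]1c1ccc(OCc2ccccc2)c(OC)c1 | intermediate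
16 | (1S)-1-[(2R,3S,4S)-4-(4-benzyloxy-3-methoxybenzyl)-2-(4-benzyloxy-3-methoxyphenyl)oxolan-3-yl]ethane-1,2-diol | OC[C@@H](O)[C@@H]1[C@H](Cc2ccc(OCc3ccccc3)c(OC)c2)CO[C@H]1c1ccc(OCc2ccccc2)c(OC)c1 | intermediate
17 | (2R,3R,4S)-4-(4-benzyloxy-3-methoxybenzyl)-2-(4-benzyloxy-3-methoxyphenyl)oxolane-3-carbaldehyde | O=C[C@@H]1[C@H](Cc2ccc(OCc3ccccc3)c(OC)c2)CO[C@H]1c1ccc(OCc2ccccc2)c(OC)c1 | intermediate
18 | [(2R,3S,4S)-4-(4-benzyloxy-3-methoxybenzyl)-2-(4-benzyloxy-3-methoxyphenyl)oxolan-3-yl]methanol | OC[C@@H]1[C@H](Cc2ccc(OCc3ccccc3)c(OC)c2)CO[C@H]1c1ccc(OCc2ccccc2)c(OC)c1 | intermediate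
19 | (R)-2-methylbutanoic acid | CC[C@@H](C)C(=O)O | starting material
20 | [(2R,3S,4S)-4-(4-benzyloxy-3-methoxybenzyl)-2-(4-benzyloxy-3-methoxyphenyl)oxolan-3-yl]methyl (2R)-2-methylbutanoate | CC[C@@H](C)C(=O)OC[C@@H]1[C@H](Cc2ccc(OCc3ccccc3)c(OC)c2)CO[C@H]1c1ccc(OCc2ccccc2)c(OC)c1 | intermediate
21 | [(2R,3S,4S)-2-(4-hydroxy-3-methoxyphenyl)-4-(4-hydroxy-3-methoxybenzyl)oxolan-3-yl]methyl (2R)-2-methylbutanoate | CC[C@@H](C)C(=O)OC[C@@H]1[C@H](Cc2ccc(O)c(OC)c2)CO[C@H]1c1ccc(O)c(OC)c1 | target

## Step count and least certain steps

Total: 12 steps. Longest linear sequence: 10 steps (steps 1, 2 and 5 to 12); steps 3 and 4 feed the key step from the side.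

**Step 5 (key step).** The most likely failure is slow or incomplete C-alkylation of enolate 11, which is flanked by the quaternary dithianyl carbon; proton transfer would then return non-alkylated material. A lesser risk is competing 1,2-addition or γ-deprotonation of 4, which would cost throughput and enantiomeric purity.

Fallback: the two bond formations are separated. Setting out from 4 and 7, the conjugate addition is run alone and quenched with aqueous NH4Cl to give the β-dithianyl lactone F1, which is purified. Its enolate is regenerated with LiN(iPr)2 in THF at −78 °C and alkylated with 9 in the presence of DMPU, rejoining the route at 12. The trans relation is again dictated by the dithianyl group, and each half can be optimised separately.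

**Step 6.** Once the carbonyl is unveiled, the lactone oxygen is β to an enolisable aryl ketone. β-Elimination with opening of the lactone can therefore set in during the hydrolysis, on work-up or on silica.

Fallback: reduction and unmasking are exchanged. Setting out from 12, LiAlH4 in THF gives the dithianyl diol F2, in which the β-oxygen is a hydroxyl and no longer a leaving group. Hydrolysis of the dithiane under the conditions of step 6 gives the hydroxy ketone F3, which should rest largely as its five-membered hemiketal. NaBH4 in MeOH reduces F3 to 14, where the route is rejoined.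

**Step 8.** The likely failures are erosion of face selectivity at C2, because the C3 substituent is branched and hydroxylated, and partial loss of the silyl group under acid, which would free a second primary hydroxyl able to close a different five-membered ring.

Fallback: the carbon is excised before the ring is closed. Setting out from 14, Bu4NF gives the tetraol F4. NaIO4 cleaves its terminal diol to an aldehyde that is held as the lactol F5, and NaBH4 gives the triol F6. CSA in CH2Cl2 then closes the ring to give 18 directly, where the route is rejoined; steps 9 and 10 fall away. In F6 only the C5 hydroxyl can reach the cation on C2 through a five-membered ring, since the other hydroxymethyl group would have to form an oxetane, and the C3 substituent is the small hydroxymethyl group for which this closure is best established.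

**Step 11.** The likely failure is partial epimerisation of the α-centre of 19 through enolisation or ketene formation from the activated acyl species, giving a diastereomeric ester that is hard to separate.

Fallback: activation is moved from the acid to the alcohol. Setting out from 18 and 19, a Mitsunobu esterification (PPh3, diisopropyl azodicarboxylate, THF, 0 °C) converts the primary alcohol into its alkoxyphosphonium ion and lets the carboxylate of 19 act only as a nucleophile. The reaction arrives at 20 without any new compound (entry F0).

## Further compounds

F1 | step 5 | (4S,5S)-4-[2-(4-benzyloxy-3-methoxyphenyl)-1,3-dithian-2-yl]-5-[(tert-butyldiphenylsilyloxy)methyl]oxolan-2-one | O=C1C[C@H](C2(c3ccc(OCc4ccccc4)c(OC)c3)SCCCS2)[C@@H](CO[Si](c2ccccc2)(c2ccccc2)C(C)(C)C)O1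
F2 | step 6 | dithianyl diol, the 1,4-diol from reduction of the lactone of 12, stereocentres as in 12 | OC[C@@H](Cc1ccc(OCc2ccccc2)c(OC)c1)[C@H](C1(c2ccc(OCc3ccccc3)c(OC)c2)SCCCS1)[C@H](O)CO[Si](c1ccccc1)(c1ccccc1)C(C)(C)C
F3 | step 6 | hydroxy ketone, the aryl ketone corresponding to F2 (open form shown) | OC[C@@H](Cc1ccc(OCc2ccccc2)c(OC)c1)[C@H](C(=O)c1ccc(OCc2ccccc2)c(OC)c1)[C@H](O)CO[Si](c1ccccc1)(c1ccccc1)C(C)(C)C
F4 | step 8 | tetraol, 14 without the silyl group | OC[C@@H](Cc1ccc(OCc2ccccc2)c(OC)c1)[C@H](C(O)c1ccc(OCc2ccccc2)c(OC)c1)[C@H](O)CO
F5 | step 8 | lactol, 4-(4-benzyloxy-3-methoxybenzyl)-3-[(4-benzyloxy-3-methoxyphenyl)(hydroxy)methyl]oxolan-2-ol with ring substituents trans, anomers and carbinol epimers | OC1OC[C@@H](Cc2ccc(OCc3ccccc3)c(OC)c2)[C@@H]1C(O)c1ccc(OCc2ccccc2)c(OC)c1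
F6 | step 8 | triol, (2S,3S)-2-(4-benzyloxy-3-methoxybenzyl)-3-[(4-benzyloxy-3-methoxyphenyl)(hydroxy)methyl]butane-1,4-diol, carbinol epimers | OC[C@@H](Cc1ccc(OCc2ccccc2)c(OC)c1)[C@H](C(O)c1ccc(OCc2ccccc2)c(OC)c1)CO
F0 | step 11 | none | none
A1 | alternative 1 | (5R)-5-[(1R,2S,5R)-menthyloxy]furan-2(5H)-one | O=C1O[C@@H](O[C@@H]2C[C@H](C)CC[C@H]2C(C)C)C=C1
A2 | alternative 1 | 1-benzyloxy-4-{chloro[(trimethylsilyl)methoxy]methyl}-2-methoxybenzene | COc1cc(C(Cl)OC[Si](C)(C)C)ccc1OCc1ccccc1
A3 | alternative 1 | aryl carbonyl ylide from A2 | [CH2-][O+]=Cc1ccc(OCc2ccccc2)c(OC)c1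
A4 | alternative 1 | cis-fused 2-aryl-oxolane menthyloxy lactone cycloadduct | O=C1O[C@@H](O[C@@H]3C[C@H](C)CC[C@H]3C(C)C)[C@@H]2CO[C@@H](c3ccc(OCc4ccccc4)c(OC)c3)[C@H]12
A5 | alternative 2 | (2R)-2-(4-benzyloxy-3-methoxyphenyl)-2,5-dihydrofuran | C1=C[C@H](c2ccc(OCc3ccccc3)c(OC)c2)OC1
A6 | alternative 2 | dichloroketene | ClC(Cl)=C=O
A7 | alternative 2 | cis-fused 2-(4-benzyloxy-3-methoxyphenyl)-6,6-dichloro-3-oxabicyclo[3.2.0]heptan-7-one | O=C1[C@H]2[C@H](c3ccc(OCc4ccccc4)c(OC)c3)OC[C@H]2C1(Cl)Cl
A8 | alternative 3 | (2S,3S)-2,3-bis(4-benzyloxy-3-methoxybenzyl)butane-1,4-diol | OC[C@@H](Cc1ccc(OCc2ccccc2)c(OC)c1)[C@H](Cc1ccc(OCc2ccccc2)c(OC)c1)CO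
A9 | alternative 3 | mono-(2R)-2-methylbutanoate of A8 | CC[C@@H](C)C(=O)OC[C@@H](Cc1ccc(OCc2ccccc2)c(OC)c1)[C@H](Cc1ccc(OCc2ccccc2)c(OC)c1)CO
A10 | alternative 3 | O,O'-dibenzyl ether of the target, identical with 20 | CC[C@@H](C)C(=O)OC[C@@H]1[C@H](Cc2ccc(OCc3ccccc3)c(OC)c2)CO[C@H]1c1ccc(OCc2ccccc2)c(OC)c1
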